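The tetralone (ring B) is opened at C1–C8a and cut back at C2–C3. This exposes the core problem: C4 is a methine bearing two similar electron-rich aryls (fused dimethoxy ring A, pendant ring C) next to methyl-bearing C3. One Pd-catalysed conjunctive coupling forms C3–CH3 and C4–ring C together, anti across an E-alkene, so each aryl is defined by the partner that delivers it. The precursor is the ate complex of methyllithium with an (E)-3,4-dimethoxystyrylboronate, which meets the ring C aryl triflate (phenol masked as tosylate). Boron carries the hindered acenaphthoquinone-derived mac diol, because pinacol esters of β-substituted alkenes divert to Suzuki coupling. The surviving C3–B bond accepts C2 and C1.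

Key step: step 6

Assumption: locants C1–C8a follow the tetralone numbering of the target and are kept for the open-chain precursors. The diol on boron is treated as a spectator ligand. The MandyPhos antipode that gives (1S,2R)-14 is fixed in a test run, both antipodes being commercial.

Step 1
Reactants: 1 acenaphthenequinone
Product: 2 cis-(1R,2S)-1,2-dimethyl-1,2-dihydroacenaphthylene-1,2-diol (meso mac diol)
Conditions: AlMe3 (3 equiv), toluene, 0 °C to rt; aqueous work-up; recrystallisation
Reagents that add atoms: trimethylaluminium, C[Al](C)C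
Why: Double 1,2-addition of a methylaluminium reagent to the 1,2-diketone, in which the second methyl should enter anti to the bulky aluminium alkoxide formed first and so give the cis (meso) diol, any trans isomer being removed by recrystallisation.

Step 2
Reactants: 3 4-ethynyl-1,2-dimethoxybenzene; 4 catecholborane; 2 mac diol
Product: 6 mac ester of (E)-2-(3,4-dimethoxyphenyl)ethenylboronic acid, via catechol alkenylboronate 5 (not isolated)
Conditions: 4 (1.1 equiv), Cy2BH (5 mol %), THF, rt; then 2 (1.0 equiv), rt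
Reagents that add atoms: none
Why: Borane-catalysed syn hydroboration of the terminal arylalkyne puts boron on the terminal carbon and gives the E-alkene, and the labile catechol ester then undergoes transesterification with the dialkyl diol 2.

Step 3
Reactants: 7 isovanillin
Product: 8 5-formyl-2-methoxyphenyl 4-methylbenzenesulfonate
Conditions: TsCl, Et3N, DMAP (cat.), CH2Cl2, 0 °C to rt
Reagents that add atoms: p-toluenesulfonyl chloride, Cc1ccc(S(=O)(=O)Cl)cc1
Why: O-sulfonylation of the phenol gives a mask that resists the later borate, carbenoid, oxidative and acidic steps and that deactivates ring C for step 9.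

Step 4
Reactants: 8 5-formyl-2-methoxyphenyl 4-methylbenzenesulfonate
Product: 10 5-hydroxy-2-methoxyphenyl 4-methylbenzenesulfonate, via aryl formate 9 (not isolated)
Conditions: mCPBA, CH2Cl2, rt; crude, then K2CO3 (cat.), MeOH, 0 °C to rt
Reagents that add atoms: mCPBA, O=C(OO)c1cccc(Cl)c1
Why: Baeyer–Villiger oxidation in which the para-methoxy-activated aryl group migrates in preference to hydride, followed by brief methanolysis of the formate that leaves the sulfonate intact.

Step 5
Reactants: 10 5-hydroxy-2-methoxyphenyl 4-methylbenzenesulfonate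
Product: 11 4-methoxy-3-(tosyloxy)phenyl trifluoromethanesulfonate
Conditions: Tf2O, pyridine, CH2Cl2, 0 °C
Reagents that add atoms: triflic anhydride, O=S(=O)(OS(=O)(=O)C(F)(F)F)C(F)(F)F
Why: Triflation of the free phenol creates the only C–O bond of 11 into which Pd(0) inserts under the conditions of step 6.

Step 6
Reactants: 6 mac ester of (E)-2-(3,4-dimethoxyphenyl)ethenylboronic acid; 12 methyllithium; 11 4-methoxy-3-(tosyloxy)phenyl trifluoromethanesulfonate
Product: 14 mac ester of (1S,2R)-1-(3,4-dimethoxyphenyl)-1-[4-methoxy-3-(tosyloxy)phenyl]propan-2-ylboronic acid, via lithium methyl(styryl)borate 13 (not isolated)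
Conditions: 12 (1.0 equiv, low-halide, Et2O), 0 °C to rt; evaporate; Pd(OAc)2 (3 mol %), MandyPhos (3.6 mol %), 11 (1.1 equiv), KOTf (1 equiv), THF, 60 °C
Reagents that add atoms: none
Why: MeLi fills the empty orbital on boron to give borate 13, Pd(0)–MandyPhos inserts into the C–OTf bond of 11 (C–OTs stays inert), and the resulting cationic arylpalladium binds the alkene of 13 and triggers a 1,2-metallate shift in which methyl moves from boron to C3 on the face opposite to Pd while Pd bonds benzylic C4, after which reductive elimination with retention forms C4–ring C. This is the Pd-catalysed enantioselective conjunctive cross-coupling of alkenylboron ate complexes with aryl triflates, in its variant for β-substituted alkenyl B(mac) esters. No ring is closed. The relative configuration of C3 and C4 follows from the stereospecific anti addition across the E-alkene, which places C3–CH3 and ring C cis once C2 and C4a are tied into ring B, and the absolute configuration of both centres follows from the alkene face that the chiral bisphosphine lets Pd bind. The step needs the metallate shift to beat direct styryl or methyl transfer to Pd (Suzuki–Miyaura path), which the hindered mac diol secures, and it needs a halide-free medium (low-halide MeLi, triflate leaving group, KOTf scavenger) so that Pd stays cationic. Regiochemistry is inherent, because the migrating group must land on the boron-bearing carbon while ring A stabilises Pd at C4, and methyl is the only carbon ligand left on boron that can migrate.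

Step 7
Reactants: 14 mac ester of (1S,2R)-1-(3,4-dimethoxyphenyl)-1-[4-methoxy-3-(tosyloxy)phenyl]propan-2-ylboronic acid
Product: 16 mac ester of (3S,4S)-4-(3,4-dimethoxyphenyl)-4-[4-methoxy-3-(tosyloxy)phenyl]-3-methylbutan-2-ylboronic acid (C2 epimers), via α-chloroboronate 15 (not isolated)
Conditions: CH2Cl2, n-BuLi, THF, −100 °C (carbenoid preformed); add 14, −100 °C to rt; then MeMgBr, −78 °C to rt
Reagents that add atoms: dichloromethane, ClCCl; methylmagnesium bromide, C[Mg]Br
Why: Matteson homologation, in which LiCHCl2 adds to boron, C3 migrates with retention and expels chloride, and MeMgBr forms a second borate whose methyl displaces the remaining chloride, so C2 arises as an epimer mixture that is harmless because C2 is set in step 10.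

Step 8
Reactants: 16 mac ester of (3S,4S)-4-(3,4-dimethoxyphenyl)-4-[4-methoxy-3-(tosyloxy)phenyl]-3-methylbutan-2-ylboronic acid (C2 epimers)
Product: 19 (3R,4S)-4-(3,4-dimethoxyphenyl)-4-[4-methoxy-3-(tosyloxy)phenyl]-2,3-dimethylbutanoic acid (C2 epimers), via α-chloroboronate 17 (not isolated), via aldehyde 18 (not isolated)
Conditions: CH2Cl2, n-BuLi, THF, −100 °C; add 16, to rt; evaporate; NaClO2, NaH2PO4, 2-methyl-2-butene, t-BuOH/THF/H2O, 0 °C to rt
Reagents that add atoms: dichloromethane, ClCCl; sodium chlorite, [Na+].[O-]Cl=O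
Why: A second Matteson homologation (C2 migrates with retention) is followed by the known chlorite oxidation of α-chloroboronic esters, where C–B oxidation releases aldehyde 18 and Pinnick oxidation in the same flask takes it to the acid, with 2-methyl-2-butene shielding the electron-rich rings from HOCl.

Step 9
Reactants: 19 (3R,4S)-4-(3,4-dimethoxyphenyl)-4-[4-methoxy-3-(tosyloxy)phenyl]-2,3-dimethylbutanoic acid (C2 epimers)
Product: 21 (3R,4R)-6,7-dimethoxy-4-[4-methoxy-3-(tosyloxy)phenyl]-2,3-dimethyl-3,4-dihydronaphthalen-1(2H)-one (C2 epimers), via mixed trifluoroacetic anhydride 20 (not isolated)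
Conditions: TFAA (2 equiv), CH2Cl2, 0 °C to rt
Reagents that add atoms: none
Why: Intramolecular Friedel–Crafts acylation closes ring B on ring A at the position para to its 3-methoxy group (the future C8a), whereas ring C is switched off because its corresponding position is para only to the electron-poor sulfonate oxygen, and C3 and C4 are not touched.

Step 10
Reactants: 21 (3R,4R)-6,7-dimethoxy-4-[4-methoxy-3-(tosyloxy)phenyl]-2,3-dimethyl-3,4-dihydronaphthalen-1(2H)-one (C2 epimers)
Product: 22 (2S,3R,4R)-4-(3-hydroxy-4-methoxyphenyl)-6,7-dimethoxy-2,3-dimethyl-3,4-dihydronaphthalen-1(2H)-one (target)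
Conditions: KOH (5 equiv), degassed EtOH/H2O, reflux, Ar; aq. HCl work-up
Reagents that add atoms: none
Why: Hydroxide cleaves the aryl sulfonate at sulfur (saponification) while reversible enolisation of the C1 ketone equilibrates C2 to the (2S) epimer, in which C2–CH3 and C3–CH3 are trans-diequatorial, whereas the (2R) epimer would hold C2–CH3 1,3-diaxial to the pseudoaxial ring C.

Compound list
1 | acenaphthenequinone | O=C1C(=O)c2cccc3cccc1c23 | starting material
2 | cis-(1R,2S)-1,2-dimethyl-1,2-dihydroacenaphthylene-1,2-diol (mac diol) | C[C@@]1(O)c2cccc3cccc(c23)[C@]1(C)O | intermediate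
3 | 4-ethynyl-1,2-dimethoxybenzene | COc1ccc(C#C)cc1OC | starting material
4 | catecholborane | B1Oc2ccccc2O1 | starting material
5 | catechol ester of (E)-2-(3,4-dimethoxyphenyl)ethenylboronic acid | COc1ccc(/C=C/B2Oc3ccccc3O2)cc1OC | intermediate
6 | mac ester of (E)-2-(3,4-dimethoxyphenyl)ethenylboronic acid | COc1ccc(/C=C/B2O[C@]3(C)c4cccc5cccc(c45)[C@]3(C)O2)cc1OC | intermediate
7 | isovanillin | COc1ccc(C=O)cc1O | starting material
8 | 5-formyl-2-methoxyphenyl 4-methylbenzenesulfonate | COc1ccc(C=O)cc1OS(=O)(=O)c1ccc(C)cc1 | intermediate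
9 | 5-(formyloxy)-2-methoxyphenyl 4-methylbenzenesulfonate | COc1ccc(OC=O)cc1OS(=O)(=O)c1ccc(C)cc1 | intermediate
10 | 5-hydroxy-2-methoxyphenyl 4-methylbenzenesulfonate | COc1ccc(O)cc1OS(=O)(=O)c1ccc(C)cc1 | intermediate
11 | 4-methoxy-3-(tosyloxy)phenyl trifluoromethanesulfonate | COc1ccc(OS(=O)(=O)C(F)(F)F)cc1OS(=O)(=O)c1ccc(C)cc1 | intermediate
12 | methyllithium | [Li]C | starting material
13 | lithium methyl[(E)-3,4-dimethoxystyryl]borate of mac diol (configuration at boron undefined) | [Li+].COc1ccc(/C=C/[B-]2(C)O[C@]3(C)c4cccc5cccc(c45)[C@]3(C)O2)cc1OC | intermediate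
14 | mac ester of (1S,2R)-1-(3,4-dimethoxyphenyl)-1-[4-methoxy-3-(tosyloxy)phenyl]propan-2-ylboronic acid | COc1ccc([C@@H]([C@@H](C)B2O[C@]3(C)c4cccc5cccc(c45)[C@]3(C)O2)c2ccc(OC)c(OC)c2)cc1OS(=O)(=O)c1ccc(C)cc1 | intermediate
15 | mac ester of (2R,3S)-1-chloro-3-(3,4-dimethoxyphenyl)-3-[4-methoxy-3-(tosyloxy)phenyl]-2-methylpropylboronic acid (CHCl epimers) | COc1ccc([C@@H]([C@@H](C)C(Cl)B2O[C@]3(C)c4cccc5cccc(c45)[C@]3(C)O2)c2ccc(OC)c(OC)c2)cc1OS(=O)(=O)c1ccc(C)cc1 | intermediate
16 | mac ester of (3S,4S)-4-(3,4-dimethoxyphenyl)-4-[4-methoxy-3-(tosyloxy)phenyl]-3-methylbutan-2-ylboronic acid (C2 epimers) | COc1ccc([C@@H]([C@@H](C)C(C)B2O[C@]3(C)c4cccc5cccc(c45)[C@]3(C)O2)c2ccc(OC)c(OC)c2)cc1OS(=O)(=O)c1ccc(C)cc1 | intermediate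
17 | mac ester of (3R,4S)-1-chloro-4-(3,4-dimethoxyphenyl)-4-[4-methoxy-3-(tosyloxy)phenyl]-2,3-dimethylbutylboronic acid (C1 and C2 epimers) | COc1ccc([C@@H]([C@@H](C)C(C)C(Cl)B2O[C@]3(C)c4cccc5cccc(c45)[C@]3(C)O2)c2ccc(OC)c(OC)c2)cc1OS(=O)(=O)c1ccc(C)cc1 | intermediate
18 | (3R,4S)-4-(3,4-dimethoxyphenyl)-4-[4-methoxy-3-(tosyloxy)phenyl]-2,3-dimethylbutanal (C2 epimers) | COc1ccc([C@@H]([C@@H](C)C(C)C=O)c2ccc(OC)c(OC)c2)cc1OS(=O)(=O)c1ccc(C)cc1 | intermediate
19 | (3R,4S)-4-(3,4-dimethoxyphenyl)-4-[4-methoxy-3-(tosyloxy)phenyl]-2,3-dimethylbutanoic acid (C2 epimers) | COc1ccc([C@@H]([C@@H](C)C(C)C(=O)O)c2ccc(OC)c(OC)c2)cc1OS(=O)(=O)c1ccc(C)cc1 | intermediate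
20 | mixed anhydride of 19 and trifluoroacetic acid | COc1ccc([C@@H]([C@@H](C)C(C)C(=O)OC(=O)C(F)(F)F)c2ccc(OC)c(OC)c2)cc1OS(=O)(=O)c1ccc(C)cc1 | intermediate
21 | (3R,4R)-6,7-dimethoxy-4-[4-methoxy-3-(tosyloxy)phenyl]-2,3-dimethyl-3,4-dihydronaphthalen-1(2H)-one (C2 epimers) | COc1ccc([C@@H]2c3cc(OC)c(OC)cc3C(=O)C(C)[C@@H]2C)cc1OS(=O)(=O)c1ccc(C)cc1 | intermediate
22 | (2S,3R,4R)-4-(3-hydroxy-4-methoxyphenyl)-6,7-dimethoxy-2,3-dimethyl-3,4-dihydronaphthalen-1(2H)-one | COc1ccc([C@@H]2c3cc(OC)c(OC)cc3C(=O)[C@@H](C)[C@@H]2C)cc1O | target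

Total step count: 10
Longest linear sequence: 8 steps (7 to 22, steps 3–10)

Steps most likely to fail

**Step 6.**
- Risk: direct transfer of the styryl or methyl group from boron to palladium may outrun the slow methyl shift. The benzylic C4–Pd bond may also lose its configuration before reductive elimination, and face selection on an aryl-substituted alkene may be weak.
- Fallback: the known enantioselective Cu/Pd-cocatalysed arylboration of alkenylarenes, which sets out from triflate 11 and comes back at acid 19.
- Triflate 11 is exchanged for bromide (LiBr, cat. [Cp*Ru(MeCN)3]OTf, DMI, 100 °C) to give 5-bromo-2-methoxyphenyl 4-methylbenzenesulfonate F1.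
- F1, commercial (E)-methylisoeugenol (COc1ccc(/C=C/C)cc1OC) and B2pin2 are joined under a chiral NHC–copper catalyst and a RuPhos–palladium catalyst with NaOt-Bu. Syn borylcupration puts boron on C3 and copper on benzylic C4. Stereoretentive transfer to arylpalladium and reductive elimination then give the pinacol boronate F2.
- Syn addition of boron and ring C to the E-propenylarene leads to the same relative configuration as in 14, and each aryl again comes from its own partner.
- The pinacol series then passes through the operations of step 7, by way of the pinacol α-chloroboronate F3 and the pinacol butan-2-ylboronate F4. The operations of step 8 follow, by way of the pinacol α-chloroboronate F5, and the series merges with the route at aldehyde 18 and acid 19.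

**Step 7.**
- Risk: borate formation and migration of the hindered C3 group next to the diarylmethyl unit may be slower than carbenoid decay, and the Grignard reagent may start to attack the sulfonate.
- Fallback: it sets out from 14 and comes back at acid 19, adding C2, its methyl and C1 as one sp2 unit.
- Isopropenyllithium (2-bromopropene, t-BuLi, −78 °C) is added to 14, followed by I2 and NaOMe. This Zweifel olefination, with retention at C3, gives the 2,3-dimethylbut-1-ene F6.
- Hydroboration with 9-BBN and oxidation with NaBO3 give the primary alcohol F7 as C2 epimers.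
- TEMPO/PhI(OAc)2 in MeCN/H2O then gives acid 19.

**Step 8.**
- Risk: hypochlorous acid released during the chlorite oxidation may chlorinate ring A, or C–B oxidation of the hindered α-chloroboronate may stall.
- Fallback: it sets out from 16 and comes back at acid 19, avoiding chlorite.
- Chloromethyllithium made in situ (BrCH2Cl, n-BuLi, THF, −78 °C to rt) homologates 16 to the primary mac boronate F8.
- NaBO3 in THF/H2O converts it into the primary alcohol F7, and TEMPO/PhI(OAc)2 oxidises this to 19.

Further compounds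
F1 | step 6 | 5-bromo-2-methoxyphenyl 4-methylbenzenesulfonate | COc1ccc(Br)cc1OS(=O)(=O)c1ccc(C)cc1
F2 | step 6 | pinacol ester of (1S,2R)-1-(3,4-dimethoxyphenyl)-1-[4-methoxy-3-(tosyloxy)phenyl]propan-2-ylboronic acid | COc1ccc([C@@H]([C@@H](C)B2OC(C)(C)C(C)(C)O2)c2ccc(OC)c(OC)c2)cc1OS(=O)(=O)c1ccc(C)cc1
F3 | step 6 | pinacol ester of (2R,3S)-1-chloro-3-(3,4-dimethoxyphenyl)-3-[4-methoxy-3-(tosyloxy)phenyl]-2-methylpropylboronic acid (CHCl epimers) | COc1ccc([C@@H]([C@@H](C)C(Cl)B2OC(C)(C)C(C)(C)O2)c2ccc(OC)c(OC)c2)cc1OS(=O)(=O)c1ccc(C)cc1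
F4 | step 6 | pinacol ester of (3S,4S)-4-(3,4-dimethoxyphenyl)-4-[4-methoxy-3-(tosyloxy)phenyl]-3-methylbutan-2-ylboronic acid (C2 epimers) | COc1ccc([C@@H]([C@@H](C)C(C)B2OC(C)(C)C(C)(C)O2)c2ccc(OC)c(OC)c2)cc1OS(=O)(=O)c1ccc(C)cc1
F5 | step 6 | pinacol ester of (3R,4S)-1-chloro-4-(3,4-dimethoxyphenyl)-4-[4-methoxy-3-(tosyloxy)phenyl]-2,3-dimethylbutylboronic acid (C1 and C2 epimers) | COc1ccc([C@@H]([C@@H](C)C(C)C(Cl)B2OC(C)(C)C(C)(C)O2)c2ccc(OC)c(OC)c2)cc1OS(=O)(=O)c1ccc(C)cc1
F6 | step 7 | 5-[(1S,2R)-1-(3,4-dimethoxyphenyl)-2,3-dimethylbut-3-en-1-yl]-2-methoxyphenyl 4-methylbenzenesulfonate | COc1ccc([C@@H]([C@@H](C)C(C)=C)c2ccc(OC)c(OC)c2)cc1OS(=O)(=O)c1ccc(C)cc1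
F7 | step 7 | (3R,4S)-4-(3,4-dimethoxyphenyl)-4-[4-methoxy-3-(tosyloxy)phenyl]-2,3-dimethylbutan-1-ol (C2 epimers) | COc1ccc([C@@H]([C@@H](C)C(C)CO)c2ccc(OC)c(OC)c2)cc1OS(=O)(=O)c1ccc(C)cc1
F8 | step 8 | mac ester of (3S,4S)-4-(3,4-dimethoxyphenyl)-4-[4-methoxy-3-(tosyloxy)phenyl]-2,3-dimethylbutylboronic acid (C2 epimers) | COc1ccc([C@@H]([C@@H](C)C(C)CB2O[C@]3(C)c4cccc5cccc(c45)[C@]3(C)O2)c2ccc(OC)c(OC)c2)cc1OS(=O)(=O)c1ccc(C)cc1
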